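**Assumptions:** 5‑Methylhex‑5‑enal is treated as not purchasable and is made in two steps. The sense of induction in step 3 is assigned from the standard diarylprolinol‑ether enamine shielding model (electrophile adds anti to the diarylmethyl group).

## Retrosynthetic overview

1. C4 carries two sterically near‑identical chains (prenyl and 3‑methylbut‑3‑enyl), so the acyclic stereotriad is built on a temporary cyclohexanone in which the future C4‑prenyl carbons are ring atoms.
2. Target ⇐ phenol TBS ether ⇐ Wittig (Ph3P=CMe2) on an aldehyde; the aldehyde and the aryl ketone both come from glycol cleavage of a 1‑aryl‑cyclohexane‑1,2‑diol (ring C1–C6 scission).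
3. Diol ⇐ ArLi addition to an α′‑hydroxy ketone ⇐ enolate hydroxylation of a 2,2,3,4‑substituted cyclohexanone.
4. Cyclohexanone ⇐ trans‑selective isopropenyl cuprate addition (sets C3), then enolate prenylation (sets quaternary C2) on an (S)‑4‑substituted 2‑methylcyclohexenone.
5. Enone ⇐ organocatalytic Michael addition of 5‑methylhex‑5‑enal to ethyl vinyl ketone (sets C4), then aldol condensation. This is the only ring formed, and it is opened again in step 9.

Numbers are given to substrates, products and every reagent that contributes atoms. Catalysts, bases and solvents appear only under Conditions.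

## Route

**Step 1**
Reactants: 1, methyl 5‑oxohexanoate; 2, methyltriphenylphosphonium bromide
Product: 3, methyl 5‑methylhex‑5‑enoate
Conditions: 2, KHMDS, THF, 0 °C → rt
Reagents that add atoms: 2, methyltriphenylphosphonium bromide, C[P+](c1ccccc1)(c1ccccc1)c1ccccc1.[Br-] (adds CH2)
Why: Wittig methylenation; the non‑stabilised ylide reacts with the ketone far faster than with the ester.

**Step 2**
Reactants: 3
Product: 4, 5‑methylhex‑5‑enal
Conditions: DIBAL‑H (1.05 equiv), CH2Cl2, −78 °C; MeOH, Rochelle salt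
Reagents that add atoms: none
Why: Low‑temperature DIBAL half‑reduction of a methyl ester stops at the tetrahedral aluminate, which releases the aldehyde on work‑up.

**Step 3**
Reactants: 4; 5, ethyl vinyl ketone (pent‑1‑en‑3‑one)
Product: 6, (S)‑2‑(3‑methylbut‑3‑en‑1‑yl)‑5‑oxoheptanal
Conditions: (R)‑2‑(methoxydiphenylmethyl)pyrrolidine (5 mol%), ethyl 3,4‑dihydroxybenzoate (20 mol%), neat, 4 °C
Reagents that add atoms: 5, ethyl vinyl ketone, C=CC(=O)CC
Why: Enamine‑catalysed asymmetric Michael addition; the (E)‑enamine is attacked on the face away from the CPh2OMe group, which with the (R)‑catalyst gives the (S)‑aldehyde (the future C4).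

**Step 4**
Reactants: 6
Product: 7, (S)‑2‑methyl‑4‑(3‑methylbut‑3‑en‑1‑yl)cyclohex‑2‑en‑1‑one
Conditions: LiOH·H2O, i‑PrOH, rt
Reagents that add atoms: none
Why: Intramolecular aldol condensation (Robinson‑type) of the ethyl ketone onto the aldehyde; only the six‑membered enone can form, and the stereocentre is carried through as the γ‑carbon.

**Step 5**
Reactants: 7; 8, isopropenylmagnesium bromide; 9, chlorotrimethylsilane
Product: 10, trimethyl{[(3S,4S)‑2‑methyl‑4‑(3‑methylbut‑3‑en‑1‑yl)‑3‑(prop‑1‑en‑2‑yl)cyclohex‑1‑en‑1‑yl]oxy}silane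
Conditions: CuBr·SMe2 (0.3 equiv), TMSCl, DMPU, THF, −78 → −40 °C; Et3N quench
Reagents that add atoms: 8, isopropenylmagnesium bromide, C=C(C)[Mg]Br; 9, TMSCl, C[Si](C)(C)Cl
Why: TMSCl‑accelerated copper‑mediated conjugate addition; the cuprate adds anti to the C4 substituent (3,4‑trans, sets C3), and the enolate is captured regiospecifically as the silyl enol ether.

**Step 6**
Reactants: 10; 11, prenyl bromide
Product: 12, (2S,3S,4S)‑2‑methyl‑2‑(3‑methylbut‑2‑en‑1‑yl)‑4‑(3‑methylbut‑3‑en‑1‑yl)‑3‑(prop‑1‑en‑2‑yl)cyclohexan‑1‑one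
Conditions: MeLi, THF, 0 °C; then DMPU, prenyl bromide, −78 → 0 °C
Reagents that add atoms: 11, prenyl bromide, CC(C)=CCBr
Why: Regiospecific lithium enolate from the enol silane, then C‑alkylation; the electrophile enters anti to the adjacent pseudoaxial C3 isopropenyl group (2,3‑trans), setting the quaternary C2.

**Step 7**
Reactants: 12; 13, 3‑phenyl‑2‑(phenylsulfonyl)oxaziridine (Davis reagent)
Product: 14, (2S,3S,4S)‑6‑hydroxy‑2‑methyl‑2‑(3‑methylbut‑2‑en‑1‑yl)‑4‑(3‑methylbut‑3‑en‑1‑yl)‑3‑(prop‑1‑en‑2‑yl)cyclohexan‑1‑one (C6 epimers, inconsequential)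
Conditions: KHMDS, THF, −78 °C; then 13
Reagents that add atoms: 13, Davis oxaziridine, O=S(=O)(N1OC1c1ccccc1)c1ccccc1 (adds O)
Why: Davis enolate hydroxylation; C6 is the only enolisable position and the oxaziridine leaves the three alkenes untouched.

**Step 8**
Reactants: 14; 15, (3‑bromophenoxy)(tert‑butyl)dimethylsilane
Product: 16, (4S,5S,6S)‑1‑[3‑(tert‑butyldimethylsilyloxy)phenyl]‑6‑methyl‑6‑(3‑methylbut‑2‑en‑1‑yl)‑4‑(3‑methylbut‑3‑en‑1‑yl)‑5‑(prop‑1‑en‑2‑yl)cyclohexane‑1,2‑diol (mixture at C1/C2, inconsequential)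
Conditions: 15, t‑BuLi, Et2O, −78 °C (gives ArLi, 3 equiv); then 14, THF, −78 → 0 °C
Reagents that add atoms: 15, (3‑bromophenoxy)(tert‑butyl)dimethylsilane, CC(C)(C)[Si](C)(C)Oc1cccc(Br)c1
Why: Br/Li exchange then 1,2‑addition of the aryllithium to the ketone; the first equivalent deprotonates the α‑OH, and the new carbinol centres are destroyed in the next step.

**Step 9**
Reactants: 16
Product: 17, (3S,4S,5S)‑6‑[3‑(tert‑butyldimethylsilyloxy)phenyl]‑5‑methyl‑5‑(3‑methylbut‑2‑en‑1‑yl)‑3‑(3‑methylbut‑3‑en‑1‑yl)‑6‑oxo‑4‑(prop‑1‑en‑2‑yl)hexanal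
Conditions: Pb(OAc)4, NaHCO3, CH2Cl2, 0 °C
Reagents that add atoms: none
Why: Criegee glycol cleavage opens the ring at C1–C6, giving the aryl ketone and the aldehyde in one operation without touching the alkenes or any stereocentre.

**Step 10**
Reactants: 17; 18, isopropyltriphenylphosphonium iodide
Product: 19, (2S,3S,4S)‑1‑[3‑(tert‑butyldimethylsilyloxy)phenyl]‑2,7‑dimethyl‑2‑(3‑methylbut‑2‑en‑1‑yl)‑4‑(3‑methylbut‑3‑en‑1‑yl)‑3‑(prop‑1‑en‑2‑yl)oct‑6‑en‑1‑one
Conditions: 18, n‑BuLi, THF, 0 °C; then 17, −78 °C → rt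
Reagents that add atoms: 18, isopropyltriphenylphosphonium iodide, CC(C)[P+](c1ccccc1)(c1ccccc1)c1ccccc1.[I-] (adds CMe2)
Why: Wittig olefination of the unhindered aldehyde completes the second prenyl group; the neopentyl, non‑enolisable aryl ketone does not react.

**Step 11**
Reactants: 19
Product: 20, (2S,3S,4S)‑1‑(3‑hydroxyphenyl)‑2,7‑dimethyl‑2‑(3‑methylbut‑2‑en‑1‑yl)‑4‑(3‑methylbut‑3‑en‑1‑yl)‑3‑(prop‑1‑en‑2‑yl)oct‑6‑en‑1‑one
Conditions: TBAF, THF, 0 °C
Reagents that add atoms: none
Why: Fluoride desilylation of the aryl silyl ether; the ketone has no α‑hydrogen and no stereocentre is epimerisable.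

## Compound list

1 | methyl 5‑oxohexanoate | CC(=O)CCCC(=O)OC | starting material
2 | methyltriphenylphosphonium bromide | C[P+](c1ccccc1)(c1ccccc1)c1ccccc1.[Br-] | starting material
3 | methyl 5‑methylhex‑5‑enoate | C=C(C)CCCC(=O)OC | intermediate
4 | 5‑methylhex‑5‑enal | C=C(C)CCCC=O | intermediate
5 | ethyl vinyl ketone | C=CC(=O)CC | starting material
6 | (S)‑2‑(3‑methylbut‑3‑en‑1‑yl)‑5‑oxoheptanal | O=C[C@@H](CCC(=C)C)CCC(=O)CC | intermediate
7 | (S)‑2‑methyl‑4‑(3‑methylbut‑3‑en‑1‑yl)cyclohex‑2‑en‑1‑one | O=C1C(C)=C[C@@H](CCC(=C)C)CC1 | intermediate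
8 | isopropenylmagnesium bromide | C=C(C)[Mg]Br | starting material
9 | chlorotrimethylsilane | C[Si](C)(C)Cl | starting material
10 | (3S,4S) TMS enol ether | C[Si](C)(C)OC1=C(C)[C@H](C(=C)C)[C@@H](CCC(=C)C)CC1 | intermediate
11 | prenyl bromide | CC(C)=CCBr | starting material
12 | (2S,3S,4S)‑2‑methyl‑2‑prenyl‑3‑isopropenyl‑4‑(3‑methylbut‑3‑enyl)cyclohexanone | O=C1[C@@](C)(CC=C(C)C)[C@H](C(=C)C)[C@@H](CCC(=C)C)CC1 | intermediate
13 | 3‑phenyl‑2‑(phenylsulfonyl)oxaziridine | O=S(=O)(N1OC1c1ccccc1)c1ccccc1 | starting material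
14 | (2S,3S,4S)‑6‑hydroxy ketone | O=C1[C@@](C)(CC=C(C)C)[C@H](C(=C)C)[C@@H](CCC(=C)C)CC1O | intermediate
15 | (3‑bromophenoxy)(tert‑butyl)dimethylsilane | CC(C)(C)[Si](C)(C)Oc1cccc(Br)c1 | starting material
16 | (4S,5S,6S)‑1‑aryl‑cyclohexane‑1,2‑diol | OC1(c2cccc(O[Si](C)(C)C(C)(C)C)c2)[C@@](C)(CC=C(C)C)[C@H](C(=C)C)[C@@H](CCC(=C)C)CC1O | intermediate
17 | (3S,4S,5S) keto aldehyde | O=C(c1cccc(O[Si](C)(C)C(C)(C)C)c1)[C@@](C)(CC=C(C)C)[C@H](C(=C)C)[C@@H](CCC(=C)C)CC=O | intermediate
18 | isopropyltriphenylphosphonium iodide | CC(C)[P+](c1ccccc1)(c1ccccc1)c1ccccc1.[I-] | starting material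
19 | TBS ether of the target | O=C(c1cccc(O[Si](C)(C)C(C)(C)C)c1)[C@@](C)(CC=C(C)C)[C@H](C(=C)C)[C@@H](CCC(=C)C)CC=C(C)C | intermediate
20 | (2S,3S,4S)‑1‑(3‑hydroxyphenyl)‑2,7‑dimethyl‑2‑(3‑methylbut‑2‑en‑1‑yl)‑4‑(3‑methylbut‑3‑en‑1‑yl)‑3‑(prop‑1‑en‑2‑yl)oct‑6‑en‑1‑one | C=C(C)CC[C@@H](CC=C(C)C)[C@@H](C(=C)C)[C@](C)(CC=C(C)C)C(=O)c1cccc(O)c1 | target

## Totals and risks

Total steps: 11. Longest linear sequence: 11 (fully linear from methyl 5‑oxohexanoate). Steps 3/4 and 10/11 can be telescoped.

Three steps most likely to fail: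

1. **Step 6, prenylation to the quaternary C2.** The axial C4 chain sits 1,3 to the incoming electrophile and may erode the trans selectivity, and O‑alkylation can compete. Fallback: put C2 under catalyst control by trapping the enolate as its allyl enol carbonate and running a Pd/PHOX decarboxylative allylation, then convert allyl to prenyl by cross‑metathesis with 2‑methyl‑2‑butene.
2. **Step 8, ArLi addition to the hindered α‑oxido ketone.** The carbonyl is flanked by a quaternary carbon and a lithium alkoxide, so addition may be slow or lose to enolisation. Fallback: cleave hydroxy ketone 14 first (Pb(OAc)4, MeOH) to the methyl ester–aldehyde, do the Wittig prenylation, then reduce the ester to the neopentyl aldehyde, add the aryllithium there and oxidise the benzylic alcohol to the ketone.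
3. **Step 5, isopropenyl cuprate addition.** The β‑carbon lies between the α‑methyl and the γ‑substituent, so the addition may be sluggish. Fallback: make the des‑methyl enone (methyl vinyl ketone in place of ethyl vinyl ketone in step 3), do the easier cuprate addition with MeI trapping, then prenylate via the thermodynamic tetrasubstituted enol silane.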